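## Retrosynthetic overview

1. The dihydropyran ring is closed last. Its O1–C2 bond and the only stereocentre come from an enantioselective 6-exo oxa-Michael addition of the phenol in the open-chain precursor (hericenone C), after a 1,3-prototropic shift in the same flask.
2. The aryl–C1' bond comes from a [1,3] O-to-C allyl shift of an aryl allyl ether, made from a phenol and an allylic chloride (Williamson).
3. The C10 allylic chloride comes in one step from isoprene and 3-methylbut-2-enoyl chloride (1,4-chloroacylation).
4. The arene comes from 3,5-dimethoxybenzyl alcohol: palmitate first (it is the final ester), then formylation and chelation-controlled mono-demethylation, with no protecting groups.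
5. Ring order: the benzene ring is bought in; the pyran ring is the only ring formed, in the final step.

Assumption: the stereocentre is read from the SMILES as (S) at C-2 of the chroman; 3, 12, 13 and 14 are drawn as the major (E)-isomers and minor (Z)-isomers are carried along, because step 7 erases that geometry.

## Route

Step 1
Reactants: 1 isoprene (2-methylbuta-1,3-diene); 2 3-methylbut-2-enoyl chloride
Product: 3 (6E)-8-chloro-2,6-dimethylocta-2,6-dien-4-one
Conditions: SnCl4 (0.2 equiv), CH2Cl2, −78 °C; aq. NaHCO3 quench
Reagents that add atoms: none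
Why: Kondakov-type Friedel–Crafts acylation of a 1,3-diene, in which the SnCl4-activated acyl chloride adds to C-1 of isoprene to give the tertiary allyl cation, which takes up chloride at its primary end to give the 1,4-adduct with the favoured (E)-trisubstituted alkene and no stereocentre.

Step 2
Reactants: 4 (3,5-dimethoxyphenyl)methanol; 5 hexadecanoic acid
Product: 6 3,5-dimethoxybenzyl hexadecanoate
Conditions: DCC, 4-(dimethylamino)pyridine (cat.), CH2Cl2, 0 °C → rt
Reagents that add atoms: none
Why: Steglich esterification of an unhindered primary benzylic alcohol, and the ester installed here is the palmitate of the target, so no protecting group is needed.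

Step 3
Reactants: 6 3,5-dimethoxybenzyl hexadecanoate
Product: 8 2-formyl-3,5-dimethoxybenzyl hexadecanoate, via iminium chloride 7 (not isolated)
Conditions: POCl3, DMF, 0 → 70 °C; then H2O, rt
Reagents that add atoms: N,N-dimethylformamide, CN(C)C=O; water, O
Why: Vilsmeier–Haack formylation, in which the chloroiminium ion attacks the position ortho to one methoxy and para to the other (C-2, equal to C-6 by symmetry), which is less hindered than C-4 between the two methoxy groups, while the ester is inert.

Step 4
Reactants: 8 2-formyl-3,5-dimethoxybenzyl hexadecanoate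
Product: 10 2-formyl-3-hydroxy-5-methoxybenzyl hexadecanoate, via aryloxydichloroborane 9 (not isolated)
Conditions: BCl3 (1.2 equiv), CH2Cl2, −78 → 0 °C; then H2O
Reagents that add atoms: none
Why: Chelation-controlled Lewis-acid ether cleavage, in which BCl3 binds the formyl oxygen and the adjacent methoxy oxygen in a six-membered chelate so that chloride removes only that methyl group and the para-methoxy group and the ester survive.

Step 5
Reactants: 10 2-formyl-3-hydroxy-5-methoxybenzyl hexadecanoate; 3 (6E)-8-chloro-2,6-dimethylocta-2,6-dien-4-one
Product: 12 3-{[(2E)-3,7-dimethyl-5-oxoocta-2,6-dien-1-yl]oxy}-2-formyl-5-methoxybenzyl hexadecanoate, via potassium phenoxide 11 (not isolated)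
Conditions: K2CO3 (1.05 equiv), DMF, 0 °C → rt
Reagents that add atoms: none
Why: Williamson ether synthesis, in which the weakly basic ortho-formyl phenoxide displaces the primary allylic chloride by SN2 at oxygen in a dipolar aprotic solvent faster than it enolises the β,γ-unsaturated ketone.

Step 6
Reactants: 12 3-{[(2E)-3,7-dimethyl-5-oxoocta-2,6-dien-1-yl]oxy}-2-formyl-5-methoxybenzyl hexadecanoate
Product: 13 4-[(2E)-3,7-dimethyl-5-oxoocta-2,6-dien-1-yl]-2-formyl-3-hydroxy-5-methoxybenzyl hexadecanoate (hericenone C)
Conditions: magnesium silicate MgSiO3 (Florisil), toluene, 90 °C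
Reagents that add atoms: none
Why: Acid-surface-promoted [1,3] O-to-C allyl shift (an intramolecular Friedel–Crafts allylation through a contact aryloxide–allyl cation pair), in which the allyl unit recombines through its primary terminus at the adjacent ortho carbon C-4, the only free ortho position and activated by both flanking oxygens.

Step 7
Reactants: 13 4-[(2E)-3,7-dimethyl-5-oxoocta-2,6-dien-1-yl]-2-formyl-3-hydroxy-5-methoxybenzyl hexadecanoate
Product: 15 [(2S)-8-formyl-5-methoxy-2-methyl-2-(4-methyl-2-oxopent-3-en-1-yl)-3,4-dihydro-2H-chromen-7-yl]methyl hexadecanoate (hericenone F), via conjugated dienone 14 (not isolated)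
Conditions: 1-[3,5-bis(trifluoromethyl)phenyl]-3-(3,3-dimethyl-1-{[tris(4-methoxyphenyl)-λ5-phosphanylidene]amino}butan-2-yl)thiourea (10 mol %, the enantiomer that furnishes the drawn configuration), toluene (0.05 M), 0 °C → rt; AcOH quench
Reagents that add atoms: none
Why: Proposed new method: the iminophosphorane deprotonates the acidic ortho-formyl phenol, the resulting aminophosphonium phenoxide moves the doubly activated C-4' proton to C-2' (1,3-prototropic shift) to give dienone 14, and the thiourea then holds the dienone carbonyl while the N–H-bound phenoxide adds 6-exo to the Si face of C-3', forming the O1–C2 bond and the (S) tetrasubstituted centre before the enolate is protonated, with E/Z isomers of 13 and 14 converging because they equilibrate through the common dienolate faster than they cyclise; the closest known reaction types are bifunctional-iminophosphorane-catalysed intramolecular oxa-Michael additions, base-catalysed 1,3-prototropic shifts of β,γ-unsaturated carbonyl compounds and amine–thiourea-catalysed chroman-forming oxa-Michael additions, which have not been shown as a tandem on a cross-conjugated β,β-disubstituted dienone to set a tetrasubstituted chroman centre.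

## Compound list

1 | isoprene (2-methylbuta-1,3-diene) | C=CC(C)=C | starting material
2 | 3-methylbut-2-enoyl chloride | CC(C)=CC(=O)Cl | starting material
3 | (6E)-8-chloro-2,6-dimethylocta-2,6-dien-4-one | ClC/C=C(\C)CC(=O)C=C(C)C | intermediate
4 | (3,5-dimethoxyphenyl)methanol | COc1cc(CO)cc(OC)c1 | starting material
5 | hexadecanoic acid (palmitic acid) | CCCCCCCCCCCCCCCC(=O)O | starting material
6 | 3,5-dimethoxybenzyl hexadecanoate | CCCCCCCCCCCCCCCC(=O)OCc1cc(OC)cc(OC)c1 | intermediate
7 | ({2-[(hexadecanoyloxy)methyl]-4,6-dimethoxyphenyl}methylidene)dimethylammonium chloride | CCCCCCCCCCCCCCCC(=O)OCc1cc(OC)cc(OC)c1C=[N+](C)C.[Cl-] | intermediate (not isolated)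
8 | 2-formyl-3,5-dimethoxybenzyl hexadecanoate | CCCCCCCCCCCCCCCC(=O)OCc1cc(OC)cc(OC)c1C=O | intermediate
9 | dichloro{2-formyl-3-[(hexadecanoyloxy)methyl]-5-methoxyphenoxy}borane | CCCCCCCCCCCCCCCC(=O)OCc1cc(OC)cc(OB(Cl)Cl)c1C=O | intermediate (not isolated)
10 | 2-formyl-3-hydroxy-5-methoxybenzyl hexadecanoate | CCCCCCCCCCCCCCCC(=O)OCc1cc(OC)cc(O)c1C=O | intermediate
11 | potassium 2-formyl-3-[(hexadecanoyloxy)methyl]-5-methoxyphenolate | CCCCCCCCCCCCCCCC(=O)OCc1cc(OC)cc([O-])c1C=O.[K+] | intermediate (not isolated)
12 | 3-{[(2E)-3,7-dimethyl-5-oxoocta-2,6-dien-1-yl]oxy}-2-formyl-5-methoxybenzyl hexadecanoate | CCCCCCCCCCCCCCCC(=O)OCc1cc(OC)cc(OC/C=C(\C)CC(=O)C=C(C)C)c1C=O | intermediate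
13 | 4-[(2E)-3,7-dimethyl-5-oxoocta-2,6-dien-1-yl]-2-formyl-3-hydroxy-5-methoxybenzyl hexadecanoate (hericenone C) | CCCCCCCCCCCCCCCC(=O)OCc1cc(OC)c(C/C=C(\C)CC(=O)C=C(C)C)c(O)c1C=O | intermediate
14 | 4-[(3E)-3,7-dimethyl-5-oxoocta-3,6-dien-1-yl]-2-formyl-3-hydroxy-5-methoxybenzyl hexadecanoate | CCCCCCCCCCCCCCCC(=O)OCc1cc(OC)c(CC/C(C)=C/C(=O)C=C(C)C)c(O)c1C=O | intermediate (not isolated)
15 | [(2S)-8-formyl-5-methoxy-2-methyl-2-(4-methyl-2-oxopent-3-en-1-yl)-3,4-dihydro-2H-chromen-7-yl]methyl hexadecanoate | CCCCCCCCCCCCCCCC(=O)OCc1cc(OC)c2c(c1C=O)O[C@](C)(CC(=O)C=C(C)C)CC2 | target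

## Step count and risks

Total steps: 7. Longest linear sequence: 6 steps (4 → 15, steps 2–7); step 1 is a one-step side branch.

**Step 7 (proposed new step).** It can fail in four ways:
- the phenoxide may be too weak a base for a fast 1,3-shift;
- retro-oxa-Michael under the basic catalyst can erode the enantiomeric excess, which is why the reaction is quenched with AcOH at full conversion;
- the aldehyde could consume free iminophosphorane by aza-Wittig reaction;
- the facial sense is a model, so the catalyst enantiomer (from L- or D-tert-leucine) that leads to the (S)-chroman has to be assigned by a test reaction.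

Fallback, setting out from 13 and coming back at 15: 13 is treated with 1,8-diazabicyclo[5.4.0]undec-7-ene (0.2 equiv) in CH2Cl2 at rt, a base-mediated isomerisation and oxa-Michael ring closure that is known chemistry for this compound class. This gives 15 as a 1:1 mixture with the (R)-enantiomer F1. The two are separated by preparative supercritical-fluid chromatography on an amylose tris(3,5-dimethylphenylcarbamate) stationary phase.

**Step 6.** The allyl group may migrate to the para carbon C-6, may be lost as the trienone with return of 10, or 13 may close prematurely to racemic chroman. Any racemic chroman must be removed by chromatography before step 7, or it lowers the final enantiomeric excess.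

Fallback, setting out from 10 and 3 and coming back at 13: 10 is converted with NaH in toluene at 0 °C into the sodium phenoxide F2. As a tight ion pair in the non-polar medium, F2 is alkylated by 3 at the ortho carbon C-4 (phenoxide ortho-C-allylation) at rt to 40 °C. This gives 13 directly and bypasses 12.

**Step 5.** K2CO3 or the phenoxide may enolise 3, leading to loss of HCl to the trienone, or may move the β,γ-alkene of 12 into conjugation.

Fallback, setting out from 3 and coming back at 12: 3 is treated with HCO2Na in DMF at rt to give the allylic formate F3. Methanolysis with NaHCO3 in MeOH at rt gives the allylic alcohol F4. F4 is coupled with 10 under neutral Mitsunobu conditions (PPh3, DIAD, THF, 0 °C) to give 12.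

## Further compounds

F1 | step 7 | [(2R)-8-formyl-5-methoxy-2-methyl-2-(4-methyl-2-oxopent-3-en-1-yl)-3,4-dihydro-2H-chromen-7-yl]methyl hexadecanoate | CCCCCCCCCCCCCCCC(=O)OCc1cc(OC)c2c(c1C=O)O[C@@](C)(CC(=O)C=C(C)C)CC2
F2 | step 6 | sodium 2-formyl-3-[(hexadecanoyloxy)methyl]-5-methoxyphenolate | CCCCCCCCCCCCCCCC(=O)OCc1cc(OC)cc([O-])c1C=O.[Na+]
F3 | step 5 | (2E)-3,7-dimethyl-5-oxoocta-2,6-dien-1-yl formate | O=COC/C=C(\C)CC(=O)C=C(C)C
F4 | step 5 | (6E)-8-hydroxy-2,6-dimethylocta-2,6-dien-4-one | OC/C=C(\C)CC(=O)C=C(C)C
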